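The dihydrofuran of the target (ring A: O1, C2, C3, C3a, C7a), with its trans 2-aryl and 3-methyl groups, is treated as a contracted flavanone. The C3–C3a bond is the former aryl–C4 bond after a 1,2-aryl shift, and the C3 methyl carbon is the extruded C4 carbonyl carbon, released as a methyl ester. A single hypervalent-iodine oxidation therefore forms C3–C3a, closes ring A and sets C3 trans to the C2 centre, which comes from an asymmetric arylation of a chromone. The precursor is the (S)-flavanone carrying the 7-benzyloxy-6,8-dimethoxy benzo ring and the trimethoxyphenyl group. Ester-to-methyl reduction, debenzylation and dearomatising allylation at C5 complete the synthesis.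

Key step: step 8

Assumption: the palladium/t-BuPyOx arylation is taken to attack the chromone on the same enone face as it attacks 3-substituted cyclohexenones, which makes (R)-t-BuPyOx the ligand for the (2S)-flavanone; the antipodal ligand is used if the sense proves opposite.

Remark: the benzo ring needs four contiguous oxygens (O1, 8-OMe, 7-OBn, 6-OMe). A 4-alkoxy-3,5-dimethoxyphenol would acylate to the isomeric 5,6,7-trioxygenated chromone, so the ring is built from 2,6-dimethoxyphenol with the fourth oxygen introduced at C3, and the benzyl group is attached only after the Lewis-acid steps.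

Step 1
Reactants: 1 2,6-dimethoxyphenol
Product: 2 2,6-dimethoxyphenyl acetate
Conditions: Ac2O, pyridine, DMAP (cat.), CH2Cl2, rt
Reagents that add atoms: acetic anhydride, CC(=O)OC(C)=O
Why: O-acylation of the phenol masks the hydroxyl as a weakly donating ester, so that the two methoxy groups and not the phenol oxygen direct the next electrophilic substitution.

Step 2
Reactants: 2 2,6-dimethoxyphenyl acetate
Product: 3 3-formyl-2,6-dimethoxyphenyl acetate
Conditions: Cl2CHOMe, TiCl4, CH2Cl2, −10 to 0 °C; then ice-water
Reagents that add atoms: dichloromethyl methyl ether, COC(Cl)Cl; water, O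
Why: Rieche formylation, a Friedel–Crafts-type substitution, should enter C3 because it is the only position ortho to one methoxy group and para to the other, whereas C4 is meta to both ethers and para only to the deactivated acetoxy group.

Step 3
Reactants: 3 3-formyl-2,6-dimethoxyphenyl acetate
Product: 5 2,4-dimethoxybenzene-1,3-diol, via aryl formate 4 (not isolated)
Conditions: mCPBA, CH2Cl2, 0 °C to rt; aq. NaHCO3 wash; then HCl (cat.), MeOH, 40 °C, under N2
Reagents that add atoms: 3-chloroperoxybenzoic acid (mCPBA), OOC(=O)c1cccc(Cl)c1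
Why: In this Dakin-type Baeyer–Villiger oxidation the electron-rich aryl group migrates to oxygen to give formate 4, and acid-catalysed methanolysis then removes both the formyl and the acetyl group to free the resorcinol.

Step 4
Reactants: 5 2,4-dimethoxybenzene-1,3-diol
Product: 6 1-(2,4-dihydroxy-3,5-dimethoxyphenyl)ethanone
Conditions: AcOH (3 equiv) in BF3·OEt2 (solvent), 85 °C; then aq. NaOAc
Reagents that add atoms: acetic acid, CC(O)=O
Why: The BF3-promoted Friedel–Crafts (Fries-type) acetylation goes to C6, the position ortho to one hydroxyl and para to the other, and it is run before any benzyl ether is present because such ethers are at risk under these Lewis-acid conditions.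

Step 5
Reactants: 6 1-(2,4-dihydroxy-3,5-dimethoxyphenyl)ethanone; 7 benzyl bromide
Product: 8 1-[4-(benzyloxy)-2-hydroxy-3,5-dimethoxyphenyl]ethanone
Conditions: K2CO3 (1.1 equiv), acetone, 50 °C
Reagents that add atoms: none
Why: Williamson etherification takes place at the 4-hydroxyl, which is para to the carbonyl group and therefore the more acidic, while the 2-hydroxyl is held in a hydrogen bond to the ketone and stays free for the chromone synthesis.

Step 6
Reactants: 8 1-[4-(benzyloxy)-2-hydroxy-3,5-dimethoxyphenyl]ethanone
Product: 10 7-(benzyloxy)-6,8-dimethoxy-4H-chromen-4-one, via enaminone 9 (not isolated)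
Conditions: Me2NCH(OMe)2, toluene, 100 °C; evaporate; then conc. HCl, CH2Cl2, 40 °C
Reagents that add atoms: N,N-dimethylformamide dimethyl acetal, COC(OC)N(C)C
Why: Condensation of the methyl ketone with the amide acetal gives enaminone 9, and acid then triggers intramolecular oxa-Michael addition of the phenol with loss of dimethylamine, the standard enaminone route to 2,3-unsubstituted chromones.

Step 7
Reactants: 10 7-(benzyloxy)-6,8-dimethoxy-4H-chromen-4-one; 11 3,4,5-trimethoxyphenylboronic acid
Product: 12 (2S)-7-(benzyloxy)-6,8-dimethoxy-2-(3,4,5-trimethoxyphenyl)-2,3-dihydro-4H-chromen-4-one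
Conditions: Pd(OCOCF3)2 (5 mol%), (R)-t-BuPyOx (6 mol%), NH4PF6 (30 mol%), H2O (5 equiv), ClCH2CH2Cl, 60 °C
Reagents that add atoms: none
Why: Enantioselective conjugate addition of the arylboronic acid to the chromone under cationic divalent-palladium/pyridine-oxazoline catalysis (a Hayashi–Miyaura-type 1,4-addition) creates C2, whose (S) configuration is set by the tert-butyl group of the (R)-ligand, which blocks one face of the enone during aryl transfer from palladium.

Step 8
Reactants: 12 (2S)-7-(benzyloxy)-6,8-dimethoxy-2-(3,4,5-trimethoxyphenyl)-2,3-dihydro-4H-chromen-4-one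
Product: 14 methyl (2S,3S)-6-(benzyloxy)-5,7-dimethoxy-2-(3,4,5-trimethoxyphenyl)-2,3-dihydro-1-benzofuran-3-carboxylate (trans), via methyl enol ether 13 (not isolated)
Conditions: PhI(OAc)2 (1.3 equiv), conc. H2SO4 (0.5 equiv), HC(OMe)3, 0 °C to rt; then aq. NaHCO3
Reagents that add atoms: trimethyl orthoformate, COC(OC)OC; water, O
Why: Acid and the orthoformate convert the ketone into enol ether 13, which the trivalent iodine reagent attacks at C3 on the face anti to the C2 aryl group; the fused aryl carbon C4a then shifts from C4 to C3 with inversion as iodobenzene leaves, and the resulting dimethoxycarbenium ion is hydrolysed to the methyl ester on work-up. This is the known oxidative 1,2-aryl shift (ring contraction) of flavanones to trans 2-aryl-2,3-dihydrobenzofuran-3-carboxylates with PhI(OAc)2 or Tl(NO3)3 in trimethyl orthoformate. Ring A (O1, C2, C3, C3a, C7a) is not closed by a cyclisation but arises when the six-membered pyranone contracts through this suprafacial 1,2-shift, which creates the C3–C3a bond. The new C3 centre is controlled by the existing C2 centre, since anti iodination followed by invertive migration places the ester trans to the aryl group, which is also the thermodynamically preferred arrangement at this epimerisable position. The step needs migration of C4a in preference to migration of the C2 aryl group (isoflavone) or elimination (flavone), and this is secured by the diequatorial conformer, in which the C3–I bond is antiperiplanar to C4–C4a, and by the high migratory aptitude of an aryl carbon that is ortho to O1 and para to the benzyloxy group. C2 is retained as long as acid-induced opening to the chalcone is suppressed by the low temperature and a short reaction time.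

Step 9
Reactants: 14 methyl (2S,3S)-6-(benzyloxy)-5,7-dimethoxy-2-(3,4,5-trimethoxyphenyl)-2,3-dihydro-1-benzofuran-3-carboxylate
Product: 15 [(2S,3R)-6-(benzyloxy)-5,7-dimethoxy-2-(3,4,5-trimethoxyphenyl)-2,3-dihydro-1-benzofuran-3-yl]methanol
Conditions: LiAlH4, THF, 0 °C; then H2O, aq. NaOH
Reagents that add atoms: none
Why: Hydride reduction of the ester with LiAlH4 gives the primary alcohol without touching the two stereocentres or the aryl ethers (the C3 descriptor changes only through the priority rules).

Step 10
Reactants: 15 [(2S,3R)-6-(benzyloxy)-5,7-dimethoxy-2-(3,4,5-trimethoxyphenyl)-2,3-dihydro-1-benzofuran-3-yl]methanol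
Product: 16 [(2S,3R)-6-(benzyloxy)-5,7-dimethoxy-2-(3,4,5-trimethoxyphenyl)-2,3-dihydro-1-benzofuran-3-yl]methyl methanesulfonate
Conditions: MsCl, Et3N, CH2Cl2, 0 °C
Reagents that add atoms: methanesulfonyl chloride, CS(=O)(=O)Cl
Why: Sulfonylation (mesylation) converts the primary alcohol into a leaving group under cold, basic, non-ionising conditions that leave the homobenzylic position intact.

Step 11
Reactants: 16 [(2S,3R)-6-(benzyloxy)-5,7-dimethoxy-2-(3,4,5-trimethoxyphenyl)-2,3-dihydro-1-benzofuran-3-yl]methyl methanesulfonate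
Product: 17 (2S,3S)-6-(benzyloxy)-5,7-dimethoxy-3-methyl-2-(3,4,5-trimethoxyphenyl)-2,3-dihydro-1-benzofuran
Conditions: LiEt3BH, THF, 0 °C to rt
Reagents that add atoms: none
Why: LiEt3BH displaces the primary mesylate by SN2 hydride delivery, the standard deoxygenation of a primary alcohol, and C2 and C3 are unaffected because C3 is no longer next to a carbonyl group.

Step 12
Reactants: 17 (2S,3S)-6-(benzyloxy)-5,7-dimethoxy-3-methyl-2-(3,4,5-trimethoxyphenyl)-2,3-dihydro-1-benzofuran
Product: 18 (2S,3S)-5,7-dimethoxy-3-methyl-2-(3,4,5-trimethoxyphenyl)-2,3-dihydro-1-benzofuran-6-ol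
Conditions: H2 (1 atm), 10% Pd/C, EtOAc, rt
Reagents that add atoms: none
Why: Catalytic hydrogenolysis cleaves the benzyl aryl ether under neutral conditions, and the reaction is stopped after one equivalent of hydrogen so that the more slowly cleaved cyclic C2–O1 benzylic ether stays intact.

Step 13
Reactants: 18 (2S,3S)-5,7-dimethoxy-3-methyl-2-(3,4,5-trimethoxyphenyl)-2,3-dihydro-1-benzofuran-6-ol
Product: 19 (2S,3S,5R)-5,7-dimethoxy-3-methyl-5-(prop-2-en-1-yl)-2-(3,4,5-trimethoxyphenyl)-3,5-dihydro-1-benzofuran-6(2H)-one
Conditions: PhI(OCOCF3)2 (1.1 equiv), allylSiMe3 (5 equiv), CH2Cl2, −78 to −30 °C; then aq. NaHCO3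
Reagents that add atoms: allyltrimethylsilane, C=CC[Si](C)(C)C
Why: Proposed new method: ligand exchange of the phenol on trivalent iodine and loss of iodobenzene should give a methoxy-stabilised phenoxenium-type cation whose C5 carbon (oxocarbenium-like, less hindered than C7 and not inductively deactivated by O1) is captured by the allylsilane with loss of the silyl group, and attack anti to the neighbouring C3 methyl group should favour the (5R) centre, probably only moderately; the closest known reaction type is the PhI(OCOCF3)2-mediated oxidative ortho-allylation of 2-alkoxy-1-naphthols with allyltrimethylsilane to 2-allyl-2-alkoxynaphthalen-1(2H)-ones, together with the PhI(OAc)2/methanol conversion of 2-methoxyphenols into ortho-quinone monoketals.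

Compound list

1 | 2,6-dimethoxyphenol | COc1cccc(OC)c1O | starting material
2 | 2,6-dimethoxyphenyl acetate | COc1cccc(OC)c1OC(C)=O | intermediate
3 | 3-formyl-2,6-dimethoxyphenyl acetate | COc1ccc(C=O)c(OC)c1OC(C)=O | intermediate
4 | 3-(formyloxy)-2,6-dimethoxyphenyl acetate (not isolated) | COc1ccc(OC=O)c(OC)c1OC(C)=O | intermediate
5 | 2,4-dimethoxybenzene-1,3-diol | COc1ccc(O)c(OC)c1O | intermediate
6 | 1-(2,4-dihydroxy-3,5-dimethoxyphenyl)ethanone | CC(=O)c1cc(OC)c(O)c(OC)c1O | intermediate
7 | benzyl bromide | BrCc1ccccc1 | starting material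
8 | 1-[4-(benzyloxy)-2-hydroxy-3,5-dimethoxyphenyl]ethanone | CC(=O)c1cc(OC)c(OCc2ccccc2)c(OC)c1O | intermediate
9 | (E)-1-[4-(benzyloxy)-2-hydroxy-3,5-dimethoxyphenyl]-3-(dimethylamino)prop-2-en-1-one (not isolated) | CN(C)/C=C/C(=O)c1cc(OC)c(OCc2ccccc2)c(OC)c1O | intermediate
10 | 7-(benzyloxy)-6,8-dimethoxy-4H-chromen-4-one | COc1cc2c(c(OC)c1OCc3ccccc3)OC=CC2=O | intermediate
11 | 3,4,5-trimethoxyphenylboronic acid | COc1cc(B(O)O)cc(OC)c1OC | starting material
12 | (2S)-7-(benzyloxy)-6,8-dimethoxy-2-(3,4,5-trimethoxyphenyl)-2,3-dihydro-4H-chromen-4-one | COc1cc2c(c(OC)c1OCc3ccccc3)O[C@H](c4cc(OC)c(OC)c(OC)c4)CC2=O | intermediate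
13 | (2S)-7-(benzyloxy)-4,6,8-trimethoxy-2-(3,4,5-trimethoxyphenyl)-2H-chromene (not isolated) | COc1cc2c(c(OC)c1OCc3ccccc3)O[C@H](c4cc(OC)c(OC)c(OC)c4)C=C2OC | intermediate
14 | methyl (2S,3S)-6-(benzyloxy)-5,7-dimethoxy-2-(3,4,5-trimethoxyphenyl)-2,3-dihydro-1-benzofuran-3-carboxylate (trans) | COc1cc2c(c(OC)c1OCc3ccccc3)O[C@H](c4cc(OC)c(OC)c(OC)c4)[C@H]2C(=O)OC | intermediate
15 | [(2S,3R)-6-(benzyloxy)-5,7-dimethoxy-2-(3,4,5-trimethoxyphenyl)-2,3-dihydro-1-benzofuran-3-yl]methanol (trans) | COc1cc2c(c(OC)c1OCc3ccccc3)O[C@H](c4cc(OC)c(OC)c(OC)c4)[C@H]2CO | intermediate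
16 | [(2S,3R)-6-(benzyloxy)-5,7-dimethoxy-2-(3,4,5-trimethoxyphenyl)-2,3-dihydro-1-benzofuran-3-yl]methyl methanesulfonate (trans) | COc1cc2c(c(OC)c1OCc3ccccc3)O[C@H](c4cc(OC)c(OC)c(OC)c4)[C@H]2COS(C)(=O)=O | intermediate
17 | (2S,3S)-6-(benzyloxy)-5,7-dimethoxy-3-methyl-2-(3,4,5-trimethoxyphenyl)-2,3-dihydro-1-benzofuran (trans) | COc1cc2c(c(OC)c1OCc3ccccc3)O[C@H](c4cc(OC)c(OC)c(OC)c4)[C@H]2C | intermediate
18 | (2S,3S)-5,7-dimethoxy-3-methyl-2-(3,4,5-trimethoxyphenyl)-2,3-dihydro-1-benzofuran-6-ol (trans) | COc1cc2c(c(OC)c1O)O[C@H](c3cc(OC)c(OC)c(OC)c3)[C@H]2C | intermediate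
19 | (2S,3S,5R)-5,7-dimethoxy-3-methyl-5-(prop-2-en-1-yl)-2-(3,4,5-trimethoxyphenyl)-3,5-dihydro-1-benzofuran-6(2H)-one | C=CC[C@@]1(OC)C=C2C(=C(OC)C1=O)O[C@H](c1cc(OC)c(OC)c(OC)c1)[C@H]2C | target

Total step count: 13. Longest linear sequence: 13 steps (1 to 19); 7 and 11 are commercial reagents that enter at steps 5 and 7.

Steps most likely to fail

Step 13 (the proposed method). The allylsilane may add at C7 or at C3a instead of C5, and the two faces of C5 may be poorly differentiated by the remote C3 methyl group. The oxidant may also consume the silane before it engages the phenol, and the acid set free may promote allyl migration in the dienone. The fallback uses known chemistry and sets out from phenol 18. Oxidation with PhI(OAc)2 in MeOH at 0 °C, the standard preparation of ortho-quinone monoketals from 2-methoxyphenols, should give (2S,3S)-5,5,7-trimethoxy-3-methyl-2-(3,4,5-trimethoxyphenyl)-3,5-dihydro-1-benzofuran-6(2H)-one F1, an isolable compound in which the site of attack can be checked. Ionisation of this ketal with Me3SiOTf in CH2Cl2 at −78 °C in the presence of allylSiMe3 (Hosomi–Sakurai substitution of a ketal alkoxy group, as practised on quinone monoketals) then replaces one methoxy group by allyl under non-oxidising conditions and comes back to the route at target 19. The C5 epimers would be separated by chromatography.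

Step 8 (key step). Acid-induced opening of the pyranone to the chalcone may erode the C2 configuration. The C2 aryl group may migrate in place of C4a, elimination may give the flavone, and the electron-rich rings may be over-oxidised. The fallback sets out from flavanone 12 and forms the same C3–C3a bond by a carbene route in which only C4a can migrate. Detrifluoroacetylative diazo transfer would proceed through (2S)-7-(benzyloxy)-6,8-dimethoxy-3-(trifluoroacetyl)-2-(3,4,5-trimethoxyphenyl)-2,3-dihydro-4H-chromen-4-one F2 (LiN(SiMe3)2, CF3CO2CH2CF3, THF, −78 °C; not isolated). Treatment with MsN3 and Et3N in MeCN would then give (2R)-7-(benzyloxy)-3-diazo-6,8-dimethoxy-2-(3,4,5-trimethoxyphenyl)-2,3-dihydro-4H-chromen-4-one F3, whose descriptor changes only through the priority rules. Photochemical Wolff rearrangement in MeOH contracts the ring and should give the trans ester together with its cis isomer, methyl (2S,3R)-6-(benzyloxy)-5,7-dimethoxy-2-(3,4,5-trimethoxyphenyl)-2,3-dihydro-1-benzofuran-3-carboxylate F4. Equilibration at C3 with NaOMe in MeOH converges on the trans ester and comes back to the route at 14.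

Step 7. The electron-rich chromone may be a sluggish acceptor, the electron-rich boronic acid may protodeboronate, and the enantioinduction may be insufficient or of the opposite sense. The fallback sets out from acetophenone 8. Claisen–Schmidt condensation with 3,4,5-trimethoxybenzaldehyde (KOH, EtOH) gives (E)-1-[4-(benzyloxy)-2-hydroxy-3,5-dimethoxyphenyl]-3-(3,4,5-trimethoxyphenyl)prop-2-en-1-one F5. Cyclisation by oxa-Michael addition (NaOAc, EtOH, reflux) gives racemic 7-(benzyloxy)-6,8-dimethoxy-2-(3,4,5-trimethoxyphenyl)-2,3-dihydro-4H-chromen-4-one F6. Preparative chromatography on a chiral stationary phase delivers the (S)-enantiomer and comes back to the route at 12, while the unwanted enantiomer is returned to F5 with base and recycled.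

Further compounds

F1 | step 13 | (2S,3S)-5,5,7-trimethoxy-3-methyl-2-(3,4,5-trimethoxyphenyl)-3,5-dihydro-1-benzofuran-6(2H)-one | COC1(OC)C=C2C(=C(OC)C1=O)O[C@H](c3cc(OC)c(OC)c(OC)c3)[C@H]2C
F2 | step 8 | (2S)-7-(benzyloxy)-6,8-dimethoxy-3-(trifluoroacetyl)-2-(3,4,5-trimethoxyphenyl)-2,3-dihydro-4H-chromen-4-one | COc1cc2c(c(OC)c1OCc3ccccc3)O[C@H](c4cc(OC)c(OC)c(OC)c4)C(C(=O)C(F)(F)F)C2=O
F3 | step 8 | (2R)-7-(benzyloxy)-3-diazo-6,8-dimethoxy-2-(3,4,5-trimethoxyphenyl)-2,3-dihydro-4H-chromen-4-one | COc1cc2c(c(OC)c1OCc3ccccc3)O[C@H](c4cc(OC)c(OC)c(OC)c4)C(=[N+]=[N-])C2=O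
F4 | step 8 | methyl (2S,3R)-6-(benzyloxy)-5,7-dimethoxy-2-(3,4,5-trimethoxyphenyl)-2,3-dihydro-1-benzofuran-3-carboxylate (cis) | COc1cc2c(c(OC)c1OCc3ccccc3)O[C@H](c4cc(OC)c(OC)c(OC)c4)[C@@H]2C(=O)OC
F5 | step 7 | (E)-1-[4-(benzyloxy)-2-hydroxy-3,5-dimethoxyphenyl]-3-(3,4,5-trimethoxyphenyl)prop-2-en-1-one | COc1cc(/C=C/C(=O)c2cc(OC)c(OCc3ccccc3)c(OC)c2O)cc(OC)c1OC
F6 | step 7 | racemic 7-(benzyloxy)-6,8-dimethoxy-2-(3,4,5-trimethoxyphenyl)-2,3-dihydro-4H-chromen-4-one | COc1cc2c(c(OC)c1OCc3ccccc3)OC(c4cc(OC)c(OC)c(OC)c4)CC2=O
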